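**Retrosynthetic overview**
1. Target ⇐ fluoride desilylation ⇐ copper-catalysed Ullmann C–O coupling of a ring A 2-bromobenzoate with a ring B 2,6-disubstituted phenol, both prenyl ethers already in place.
2. Ring A bromobenzoate ⇐ ortho-lithiation/carboxylation of 3-bromo-5-methylphenyl prenyl ether ⇐ 3-bromo-5-methylphenol ⇐ (Sandmeyer, Bucherer-type amination) orcinol.
3. Orcinol carbocycle ⇐ key C–C bond: intermolecular Michael addition of methyl acetoacetate to methyl crotonate, Dieckmann closure, then bromination/decarboxylative aromatisation.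
4. Ring B phenol ⇐ 2-hydroxy-5-methoxybenzaldehyde by bromination, copper-mediated hydroxylation, selective 3-O-prenylation, reduction and O-silylation.
5. Ring order: ring A is the only ring built (step 1, aromatised in step 2); ring B is bought as an arene; the rings are joined in the last step but one.

Assumption: the target has no stereocentre and no E/Z-isomeric double bond (both alkenes are prenyl groups), so it is achiral and the SMILES as given is the single compound to be made.

**Route**

Step 1
Reactants: 1 methyl acetoacetate (methyl 3-oxobutanoate); 2 methyl (E)-but-2-enoate (methyl crotonate)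
Product: 4 methyl 2-methyl-4,6-dioxocyclohexane-1-carboxylate, via Michael adduct 3 (not isolated)
Conditions: NaOMe (1.05 equiv), MeOH, reflux, 4 h; then aq. HCl, 0 °C
Reagents that add atoms: none
Why: Intermolecular Michael addition of the acetoacetate enolate to the crotonate β-carbon joins the two four-carbon fragments, and the methyl-ketone enolate of adduct 3 then closes ring A by Dieckmann (intramolecular Claisen) condensation onto the distal ester, pulled through by the stabilised 1,3-dione enolate; the two stereocentres formed are uncontrolled and are erased on aromatisation in step 2.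

Step 2
Reactants: 4 methyl 2-methyl-4,6-dioxocyclohexane-1-carboxylate
Product: 8 orcinol (5-methylbenzene-1,3-diol), via bromo keto ester 5 (not isolated), via methyl orsellinate 6 (not isolated), via orsellinic acid 7 (not isolated)
Conditions: Br2 (1.0 equiv), DMF, 0 °C to rt; then 150 °C, 8 h
Reagents that add atoms: none
Why: Bromination between the carbonyl groups and loss of HBr aromatises the dione to methyl orsellinate, whose ortho-hydroxy methyl ester is dealkylated by bromide in hot DMF (Krapcho-type SN2 at methyl) and whose 2,4-dihydroxybenzoic acid then decarboxylates thermally, the same one-pot sequence used to make olivetol from the pentyl homologue of 4.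

Step 3
Reactants: 8 orcinol
Product: 9 3-amino-5-methylphenol
Conditions: 28% aq. NH3, NH4Cl (0.5 equiv), 180 °C, autoclave, 40 h
Reagents that add atoms: ammonia, N
Why: Bucherer-type amination in which the keto tautomer of the resorcinol condenses with ammonia to an enaminone that re-aromatises; 8 is symmetric and the aminophenol ketonises far less readily, so only one hydroxyl is exchanged for NH2.

Step 4
Reactants: 9 3-amino-5-methylphenol
Product: 11 3-bromo-5-methylphenol, via diazonium bromide 10 (not isolated)
Conditions: NaNO2, 48% aq. HBr, 0–5 °C; then CuBr (20 mol %), 48% aq. HBr, 70 °C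
Reagents that add atoms: hydrogen bromide, Br
Why: Diazotisation in strong acid (which suppresses azo coupling to the free phenol) followed by the Sandmeyer reaction replaces NH2 by Br at the same carbon with no regiochemical ambiguity.

Step 5
Reactants: 11 3-bromo-5-methylphenol
Product: 12 1-bromo-3-methyl-5-[(3-methylbut-2-en-1-yl)oxy]benzene
Conditions: prenyl bromide (1.2 equiv), K2CO3, DMF, rt
Reagents that add atoms: 1-bromo-3-methylbut-2-ene (prenyl bromide), CC(C)=CCBr
Why: Williamson etherification in which the phenoxide attacks the primary allylic bromide by SN2 under mild conditions that give O- rather than C-prenylation.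

Step 6
Reactants: 12 1-bromo-3-methyl-5-[(3-methylbut-2-en-1-yl)oxy]benzene
Product: 14 methyl 2-bromo-4-methyl-6-[(3-methylbut-2-en-1-yl)oxy]benzoate, via aryllithium 13 (not isolated)
Conditions: LiN(iPr)2 (1.1 equiv), THF, −78 °C, 1 h; then ClCO2Me (2.5 equiv), −78 °C to rt
Reagents that add atoms: methyl chloroformate, COC(=O)Cl
Why: Directed ortho-metalation removes the hydrogen flanked by Br and the alkoxy group (by far the most acidic ring C–H) without bromine–lithium exchange, the ortho-bromoaryllithium is stable to benzyne formation at −78 °C, and acylation with methyl chloroformate stops at the hindered ester.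

Step 7
Reactants: 15 2-hydroxy-5-methoxybenzaldehyde
Product: 16 3-bromo-2-hydroxy-5-methoxybenzaldehyde
Conditions: Br2 (1.05 equiv), NaOAc, AcOH, rt
Reagents that add atoms: bromine, BrBr
Why: Electrophilic aromatic bromination is directed by the phenol to its only free ortho position, since the para position carries OMe and the positions ortho to OMe are deactivated by the ortho/para aldehyde.

Step 8
Reactants: 16 3-bromo-2-hydroxy-5-methoxybenzaldehyde
Product: 17 2,3-dihydroxy-5-methoxybenzaldehyde
Conditions: 8% aq. NaOH, Cu powder (5 mol %), reflux, N2, 24 h; then aq. HCl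
Reagents that add atoms: sodium hydroxide, [Na+].[OH-]
Why: Copper-mediated Ullmann-type hydroxylation of an ortho-bromophenoxide, the transformation that converts 5-bromovanillin into 5-hydroxyvanillin; the phenoxide-conjugated aldehyde resists the Cannizzaro reaction and exclusion of air protects the catechol.

Step 9
Reactants: 17 2,3-dihydroxy-5-methoxybenzaldehyde
Product: 18 2-hydroxy-5-methoxy-3-[(3-methylbut-2-en-1-yl)oxy]benzaldehyde
Conditions: NaH (2.2 equiv), DMSO, rt, 1 h; prenyl bromide (1.0 equiv), rt; then aq. HCl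
Reagents that add atoms: 1-bromo-3-methylbut-2-ene (prenyl bromide), CC(C)=CCBr
Why: Williamson etherification of the dianion, in which the 3-phenoxide (neither conjugated with nor chelated to the aldehyde) is much the more nucleophilic oxygen, so one equivalent of prenyl bromide alkylates O-3 selectively.

Step 10
Reactants: 18 2-hydroxy-5-methoxy-3-[(3-methylbut-2-en-1-yl)oxy]benzaldehyde
Product: 19 2-(hydroxymethyl)-4-methoxy-6-[(3-methylbut-2-en-1-yl)oxy]phenol
Conditions: NaBH4, MeOH, 0 °C
Reagents that add atoms: none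
Why: Chemoselective NaBH4 reduction of the aldehyde to the benzylic alcohol leaves the alkene and the aryl ethers untouched.

Step 11
Reactants: 19 2-(hydroxymethyl)-4-methoxy-6-[(3-methylbut-2-en-1-yl)oxy]phenol
Product: 20 2-{[(tert-butyldimethylsilyl)oxy]methyl}-4-methoxy-6-[(3-methylbut-2-en-1-yl)oxy]phenol
Conditions: TBSCl (1.05 equiv), imidazole, CH2Cl2, 0 °C
Reagents that add atoms: tert-butyldimethylsilyl chloride, CC(C)(C)[Si](C)(C)Cl
Why: Silyl protection in which the unhindered primary benzylic alcohol is silylated much faster than the di-ortho-substituted, hydrogen-bonded phenol, which must stay free for the coupling.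

Step 12
Reactants: 14 methyl 2-bromo-4-methyl-6-[(3-methylbut-2-en-1-yl)oxy]benzoate; 20 2-{[(tert-butyldimethylsilyl)oxy]methyl}-4-methoxy-6-[(3-methylbut-2-en-1-yl)oxy]phenol
Product: 21 methyl 2-[2-{[(tert-butyldimethylsilyl)oxy]methyl}-4-methoxy-6-[(3-methylbut-2-en-1-yl)oxy]phenoxy]-4-methyl-6-[(3-methylbut-2-en-1-yl)oxy]benzoate
Conditions: CuI (10 mol %), picolinic acid (20 mol %), K3PO4 (2 equiv), DMSO, 90 °C, 24 h
Reagents that add atoms: none
Why: Ullmann diaryl ether synthesis in which the ortho ester activates the C–Br bond toward the copper phenoxide, the picolinate ligand is the one suited to hindered 2,6-disubstituted phenols, and 90 °C is below the temperature at which aryl prenyl ethers undergo Claisen rearrangement.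

Step 13
Reactants: 21 methyl 2-[2-{[(tert-butyldimethylsilyl)oxy]methyl}-4-methoxy-6-[(3-methylbut-2-en-1-yl)oxy]phenoxy]-4-methyl-6-[(3-methylbut-2-en-1-yl)oxy]benzoate
Product: 22 methyl 2-[2-(hydroxymethyl)-4-methoxy-6-[(3-methylbut-2-en-1-yl)oxy]phenoxy]-4-methyl-6-[(3-methylbut-2-en-1-yl)oxy]benzoate
Conditions: Bu4NF (1.2 equiv), AcOH (1.2 equiv), THF, 0 °C to rt
Reagents that add atoms: none
Why: Fluoride-induced desilylation (Si–F bond formation) frees the primary alcohol, and the acetic acid buffer keeps the alkoxide from attacking the neighbouring methyl ester.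

**Compound list**
1 | methyl acetoacetate (methyl 3-oxobutanoate) | CC(=O)CC(=O)OC | starting material
2 | methyl (E)-but-2-enoate (methyl crotonate) | C/C=C/C(=O)OC | starting material
3 | dimethyl 2-acetyl-3-methylpentanedioate (Michael adduct, stereoisomer mixture, not isolated) | COC(=O)CC(C)C(C(C)=O)C(=O)OC | intermediate
4 | methyl 2-methyl-4,6-dioxocyclohexane-1-carboxylate (racemic diastereomer/enol mixture) | COC(=O)C1C(C)CC(=O)CC1=O | intermediate
5 | methyl 5-bromo-2-methyl-4,6-dioxocyclohexane-1-carboxylate (stereoisomer mixture, not isolated) | COC(=O)C1C(C)CC(=O)C(Br)C1=O | intermediate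
6 | methyl 2,4-dihydroxy-6-methylbenzoate (methyl orsellinate, not isolated) | COC(=O)c1c(C)cc(O)cc1O | intermediate
7 | 2,4-dihydroxy-6-methylbenzoic acid (orsellinic acid, not isolated) | Cc1cc(O)cc(O)c1C(=O)O | intermediate
8 | 5-methylbenzene-1,3-diol (orcinol) | Cc1cc(O)cc(O)c1 | intermediate
9 | 3-amino-5-methylphenol | Cc1cc(N)cc(O)c1 | intermediate
10 | 3-hydroxy-5-methylbenzenediazonium bromide (not isolated) | Cc1cc(O)cc([N+]#N)c1.[Br-] | intermediate
11 | 3-bromo-5-methylphenol | Cc1cc(O)cc(Br)c1 | intermediate
12 | 1-bromo-3-methyl-5-[(3-methylbut-2-en-1-yl)oxy]benzene | Cc1cc(Br)cc(OCC=C(C)C)c1 | intermediate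
13 | {2-bromo-4-methyl-6-[(3-methylbut-2-en-1-yl)oxy]phenyl}lithium (not isolated) | [Li]c1c(Br)cc(C)cc1OCC=C(C)C | intermediate
14 | methyl 2-bromo-4-methyl-6-[(3-methylbut-2-en-1-yl)oxy]benzoate | COC(=O)c1c(Br)cc(C)cc1OCC=C(C)C | intermediate
15 | 2-hydroxy-5-methoxybenzaldehyde | COc1ccc(O)c(C=O)c1 | starting material
16 | 3-bromo-2-hydroxy-5-methoxybenzaldehyde | COc1cc(Br)c(O)c(C=O)c1 | intermediate
17 | 2,3-dihydroxy-5-methoxybenzaldehyde | COc1cc(O)c(O)c(C=O)c1 | intermediate
18 | 2-hydroxy-5-methoxy-3-[(3-methylbut-2-en-1-yl)oxy]benzaldehyde | COc1cc(OCC=C(C)C)c(O)c(C=O)c1 | intermediate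
19 | 2-(hydroxymethyl)-4-methoxy-6-[(3-methylbut-2-en-1-yl)oxy]phenol | COc1cc(CO)c(O)c(OCC=C(C)C)c1 | intermediate
20 | 2-{[(tert-butyldimethylsilyl)oxy]methyl}-4-methoxy-6-[(3-methylbut-2-en-1-yl)oxy]phenol | COc1cc(CO[Si](C)(C)C(C)(C)C)c(O)c(OCC=C(C)C)c1 | intermediate
21 | methyl 2-[2-{[(tert-butyldimethylsilyl)oxy]methyl}-4-methoxy-6-[(3-methylbut-2-en-1-yl)oxy]phenoxy]-4-methyl-6-[(3-methylbut-2-en-1-yl)oxy]benzoate | COC(=O)c1c(OCC=C(C)C)cc(C)cc1Oc1c(CO[Si](C)(C)C(C)(C)C)cc(OC)cc1OCC=C(C)C | intermediate
22 | methyl 2-[2-(hydroxymethyl)-4-methoxy-6-[(3-methylbut-2-en-1-yl)oxy]phenoxy]-4-methyl-6-[(3-methylbut-2-en-1-yl)oxy]benzoate (CNP0561346.0, achiral) | COC(=O)c1c(OCC=C(C)C)cc(C)cc1Oc1c(CO)cc(OC)cc1OCC=C(C)C | target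

**Step count**
Total steps: 13. Longest linear sequence: 8 (steps 1–6, then 12 and 13); the ring B branch is 5 steps (7–11) before the coupling.

**Three steps most likely to fail, with fallbacks**

Step 12 (Ullmann coupling of a di-ortho-substituted phenol with an ortho-substituted bromide; may stall or debrominate). The fallback sets out from 12 and comes back at 21. Compound 12 is lithiated as in step 6 (LiN(iPr)2, THF, −78 °C) and quenched with CO2 to give 2-bromo-4-methyl-6-[(3-methylbut-2-en-1-yl)oxy]benzoic acid F1. As its potassium salt, this acid is condensed with phenol 20 (CuI 10 mol %, K2CO3, DMF, 100 °C); the ortho-carboxylate holds copper next to the C–Br bond, as in the classical Ullmann–Goldberg reactions of 2-halobenzoic acids. This gives 2-[2-{[(tert-butyldimethylsilyl)oxy]methyl}-4-methoxy-6-[(3-methylbut-2-en-1-yl)oxy]phenoxy]-4-methyl-6-[(3-methylbut-2-en-1-yl)oxy]benzoic acid F2. Methylation (MeI, K2CO3, DMF, rt) then returns 21.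

Step 3 (harsh amination of orcinol; risk of low conversion or some diamine). The fallback sets out from 4 and comes back at 11, replacing steps 2–4 by a route that never passes through the diol. Keto ester 4 is saponified and decarboxylated (aq. NaOH, reflux; then HCl, reflux) to 5-methylcyclohexane-1,3-dione F3. PBr3 (CH2Cl2, 0 °C to rt) converts the vinylogous acid into 3-bromo-5-methylcyclohex-2-en-1-one F4. CuBr2 (2.2 equiv) with LiBr in refluxing MeCN then brominates the alpha' position to give 3,6-dibromo-5-methylcyclohex-2-en-1-one F5, which loses HBr in the same pot; the resulting dienone tautomerises to 11.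

Step 8 (copper/hydroxide displacement on an aldehyde-bearing bromophenol; the catechol product is oxidation-prone). The fallback sets out from 16 and comes back at 18, replacing steps 8 and 9 and never freeing the catechol. Compound 16 is protected (MOMCl, iPr2NEt, CH2Cl2) as 3-bromo-5-methoxy-2-(methoxymethoxy)benzaldehyde F6. Miyaura borylation (B2pin2, Pd(dppf)Cl2 3 mol %, KOAc, dioxane, 90 °C) gives 5-methoxy-2-(methoxymethoxy)-3-(4,4,5,5-tetramethyl-1,3,2-dioxaborolan-2-yl)benzaldehyde F7. Oxidation (NaBO3·4H2O, THF/H2O, rt) gives 3-hydroxy-5-methoxy-2-(methoxymethoxy)benzaldehyde F8. Prenyl bromide with K2CO3 in DMF gives 5-methoxy-2-(methoxymethoxy)-3-[(3-methylbut-2-en-1-yl)oxy]benzaldehyde F9. Mild acetal cleavage (pyridinium p-toluenesulfonate, MeOH, 50 °C) then returns 18.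

**Further compounds**
F1 | step 12 | 2-bromo-4-methyl-6-[(3-methylbut-2-en-1-yl)oxy]benzoic acid | OC(=O)c1c(Br)cc(C)cc1OCC=C(C)C
F2 | step 12 | 2-[2-{[(tert-butyldimethylsilyl)oxy]methyl}-4-methoxy-6-[(3-methylbut-2-en-1-yl)oxy]phenoxy]-4-methyl-6-[(3-methylbut-2-en-1-yl)oxy]benzoic acid | OC(=O)c1c(OCC=C(C)C)cc(C)cc1Oc1c(CO[Si](C)(C)C(C)(C)C)cc(OC)cc1OCC=C(C)C
F3 | step 3 | 5-methylcyclohexane-1,3-dione | CC1CC(=O)CC(=O)C1
F4 | step 3 | 3-bromo-5-methylcyclohex-2-en-1-one (racemic) | CC1CC(=O)C=C(Br)C1
F5 | step 3 | 3,6-dibromo-5-methylcyclohex-2-en-1-one (diastereomer mixture) | CC1CC(Br)=CC(=O)C1Br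
F6 | step 8 | 3-bromo-5-methoxy-2-(methoxymethoxy)benzaldehyde | COCOc1c(Br)cc(OC)cc1C=O
F7 | step 8 | 5-methoxy-2-(methoxymethoxy)-3-(4,4,5,5-tetramethyl-1,3,2-dioxaborolan-2-yl)benzaldehyde | COCOc1c(B2OC(C)(C)C(C)(C)O2)cc(OC)cc1C=O
F8 | step 8 | 3-hydroxy-5-methoxy-2-(methoxymethoxy)benzaldehyde | COCOc1c(O)cc(OC)cc1C=O
F9 | step 8 | 5-methoxy-2-(methoxymethoxy)-3-[(3-methylbut-2-en-1-yl)oxy]benzaldehyde | COCOc1c(OCC=C(C)C)cc(OC)cc1C=O
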